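**Retrosynthetic overview**
1. The diene chain is cut at its disubstituted C=C (Julia–Kocienski) into ring A sulfone 13 and ring B enal 35; the enal and both CH2OH groups of ring B are carried as esters until the end (LiAlH4, then MnO2).
2. Ring B is numbered C1 (quaternary, CH2OH), C2 (CH, hydroxypropyl), C3 (sp2 carbon of the enal), C4, C5 (CH2), C6 (C(OH)CH3); it is closed at C5–C6 by an SmI2 Barbier cyclisation of iodo keto ester 31.
3. Feature that allows this: C6 is a carbinol carbon next to quaternary C1, which bears a one-carbon oxygenated group. At the ketone/tert-butyl ester level these form a β-keto ester that chelates samarium, and C5 is the outer carbon of a two-carbon arm on C3. The C–I carbon and the C=O carbon are both acceptors and are joined after reductive polarity reversal.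
4. The (Z)-tetrasubstituted enoate is fixed before ring closure (E-enol tosylate, Suzuki coupling with retention). C1 and C2 are set on a butyrolactone template (copper hydride reduction, alkylation anti to the side chain), which is then opened with MeLi.
5. Ring order: ring A is carried from 2-methylcyclohexenone (conjugate addition, Shapiro, hydroboration, methylenation); the temporary lactone ring is opened in step 13; ring B is formed last, in step 21.

Key step: step 21

Assumption: the ligand enantiomers used in steps 1 and 10 are those taken to give the configurations drawn for 3 and 18; the route depends on those configurations, not on the ligand descriptor.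

Abbreviation used in names: TBDPS = tert-butyl(diphenyl)silyl.

**Ring A sulfone**

Step 1
Reactants: 1 2-methylcyclohex-2-en-1-one
Product: 3 (3S)-2,2,3-trimethylcyclohexan-1-one, via magnesium enolate 2 (not isolated)
Conditions: MeMgBr, Cu(OTf)2 (3 mol %), chiral N-heterocyclic carbene ligand (4 mol %), Et2O, −30 °C; then MeI, DMPU, −30 °C → rt
Reagents that add atoms: methylmagnesium bromide (C[Mg]Br); iodomethane (CI)
Why: Copper-catalysed asymmetric conjugate addition sets the C3 methyl stereocentre under ligand control, and the regiodefined magnesium enolate is C-methylated at C2 (enolate trapping), which builds the gem-dimethyl carbon without a further stereocentre.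

Step 2
Reactants: 3 (3S)-2,2,3-trimethylcyclohexan-1-one; 4 2,4,6-tri(propan-2-yl)benzenesulfonohydrazide
Product: 5 trisylhydrazone of 3
Conditions: MeOH, HCl (cat.), rt
Reagents that add atoms: none
Why: Condensation of the ketone with the sulfonyl hydrazide gives the hydrazone needed for the Shapiro reaction and leaves the stereocentre untouched.

Step 3
Reactants: 5 trisylhydrazone of 3
Product: 7 [(5S)-5,6,6-trimethylcyclohex-1-en-1-yl]methanol, via vinyllithium 6 (not isolated)
Conditions: n-BuLi (2.2 equiv), TMEDA, THF, −78 → 0 °C; then (CH2O)n, 0 °C → rt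
Reagents that add atoms: formaldehyde (C=O)
Why: Shapiro reaction: only the CH2 side can be deprotonated because the other α-carbon is quaternary, so loss of sulfinate and N2 should give one vinyllithium, which is hydroxymethylated.

Step 4
Reactants: 7 [(5S)-5,6,6-trimethylcyclohex-1-en-1-yl]methanol
Product: 9 (1S,2R,4S)-2-(hydroxymethyl)-3,3,4-trimethylcyclohexan-1-ol, via alkylborane 8 (not isolated)
Conditions: BH3·THF, THF, 0 °C → rt; then NaOH, H2O2, 0 °C → rt
Reagents that add atoms: hydrogen peroxide (OO)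
Why: Hydroboration–oxidation: H and B add cis from the ring face opposite the pseudo-axial methyl of the neighbouring gem-dimethyl carbon, boron going to the ring CH, so that CH2OH should come out cis to the ring methyl (the cis-1,3 relation of ring A).

Step 5
Reactants: 9 (1S,2R,4S)-2-(hydroxymethyl)-3,3,4-trimethylcyclohexan-1-ol
Product: 10 (1S,2S,4S)-3,3,4-trimethyl-2-{[(1-phenyl-1H-tetrazol-5-yl)sulfanyl]methyl}cyclohexan-1-ol
Conditions: 1-phenyl-1H-tetrazole-5-thiol, PPh3, DIAD, THF, 0 °C → rt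
Reagents that add atoms: 1-phenyl-1H-tetrazole-5-thiol (Sc1nnnn1-c1ccccc1)
Why: Mitsunobu thioetherification should occur only at the primary hydroxyl, the hindered secondary alcohol being left, and no stereocentre is involved.

Step 6
Reactants: 10 (1S,2S,4S)-hydroxy sulfide
Product: 11 (2S,4S)-3,3,4-trimethyl-2-{[(1-phenyl-1H-tetrazol-5-yl)sulfanyl]methyl}cyclohexan-1-one
Conditions: Dess–Martin periodinane, NaHCO3, CH2Cl2, rt
Reagents that add atoms: none
Why: Dess–Martin oxidation of the secondary alcohol tolerates the thioether, and the α-stereocentre is kept because the cis (diequatorial) 2,4-isomer is also the more stable one.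

Step 7
Reactants: 11 (2S,4S)-keto sulfide
Product: 12 1-phenyl-5-({[(1R,3S)-2,2,3-trimethyl-6-methylidenecyclohexyl]methyl}sulfanyl)-1H-tetrazole
Conditions: Zn, CH2Br2, TiCl4, THF/CH2Cl2, 0 °C → rt
Reagents that add atoms: dibromomethane (BrCBr)
Why: Lombardo methylenation uses a non-basic gem-dimetallic reagent, so the enolisable β-thio ketone should give the exocyclic alkene without β-elimination of thiolate or epimerisation.

Step 8
Reactants: 12 ring A sulfide
Product: 13 1-phenyl-5-({[(1R,3S)-2,2,3-trimethyl-6-methylidenecyclohexyl]methyl}sulfonyl)-1H-tetrazole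
Conditions: (NH4)6Mo7O24·4H2O (cat.), H2O2 (30 %), EtOH, 0 °C → rt
Reagents that add atoms: hydrogen peroxide (OO)
Why: Molybdate-catalysed peroxide oxidation of the sulfide gives the Julia–Kocienski sulfone, and the hindered 1,1-disubstituted alkene is not expected to be epoxidised.

**Ring B**

Step 9
Reactants: 14 tert-butyl(diphenyl)(prop-2-en-1-yloxy)silane; 15 4-bromofuran-2(5H)-one
Product: 17 4-[3-(TBDPS-oxy)propyl]furan-2(5H)-one, via alkyl-9-BBN 16 (not isolated)
Conditions: 9-BBN, THF, 0 °C → rt; then 15, Pd(dppf)Cl2 (5 mol %), K3PO4 (aq), DMF, 50 °C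
Reagents that add atoms: none
Why: Anti-Markovnikov hydroboration of the allyl ether followed by B-alkyl Suzuki–Miyaura coupling with the vinylogous acyl bromide attaches the three-carbon silyloxy chain to C4 of the butenolide.

Step 10
Reactants: 17 4-[3-(TBDPS-oxy)propyl]furan-2(5H)-one
Product: 18 (4S)-4-[3-(TBDPS-oxy)propyl]oxolan-2-one
Conditions: Cu(OAc)2 (5 mol %), (R)-p-tol-BINAP (5.5 mol %), (EtO)2MeSiH, t-BuOH, toluene, 0 °C → rt
Reagents that add atoms: none
Why: Copper hydride catalysed asymmetric conjugate reduction delivers hydride to C4 of the butenolide on the face chosen by the chiral bisphosphine and so sets the stereocentre that becomes C2 of ring B.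

Step 11
Reactants: 18 (4S)-4-[3-(TBDPS-oxy)propyl]oxolan-2-one
Product: 19 tert-butyl (3S,4S)-2-oxo-4-[3-(TBDPS-oxy)propyl]oxolane-3-carboxylate
Conditions: LiHMDS (2.2 equiv), THF, −78 °C; then Boc2O, −78 °C → rt
Reagents that add atoms: di-tert-butyl dicarbonate (CC(C)(C)OC(=O)OC(=O)OC(C)(C)C)
Why: Claisen-type C-acylation of the lactone enolate gives the malonate-type lactone, held as its enolate by the second equivalent of base; the new CH centre (trans, epimerisable) is erased in step 12.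

Step 12
Reactants: 19 tert-butyl (3S,4S)-2-oxo-4-[3-(TBDPS-oxy)propyl]oxolane-3-carboxylate; 20 2-(2-bromoethyl)-1,3-dioxolane
Product: 21 tert-butyl (3R,4S)-3-[2-(1,3-dioxolan-2-yl)ethyl]-2-oxo-4-[3-(TBDPS-oxy)propyl]oxolane-3-carboxylate
Conditions: NaH, DMF, 0 °C; then 20, NaI (cat.), 45 °C
Reagents that add atoms: none
Why: SN2 alkylation of the stabilised enolate creates the quaternary stereocentre; the bromide approaches the planar enolate anti to the C4 side chain, so the acetal arm ends trans and the tert-butyl ester cis to it (1,2-induction in the five-membered template).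

Step 13
Reactants: 21 quaternary lactone
Product: 22 tert-butyl (2R,3S)-2-acetyl-2-[2-(1,3-dioxolan-2-yl)ethyl]-3-(hydroxymethyl)-6-(TBDPS-oxy)hexanoate (in equilibrium with its five-membered hemiketal)
Conditions: MeLi (1.1 equiv), THF, −78 °C; AcOH quench at −78 °C
Reagents that add atoms: methyllithium (C[Li])
Why: Methyllithium adds to the lactone carbonyl, which is more electrophilic and less shielded than the tert-butyl ester; the lithium lactolate survives at −78 °C and gives the methyl ketone and the free primary alcohol on cold acidic quench, with both stereocentres untouched.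

Step 14
Reactants: 22 hydroxy ketone
Product: 23 tert-butyl (2R,3S)-2-acetyl-2-[2-(1,3-dioxolan-2-yl)ethyl]-3-formyl-6-(TBDPS-oxy)hexanoate
Conditions: Dess–Martin periodinane, NaHCO3, CH2Cl2, rt
Reagents that add atoms: none
Why: Dess–Martin oxidation of the primary alcohol, which reacts through the open hydroxy ketone form, gives the aldehyde under buffered conditions that should not epimerise the α-CH.

Step 15
Reactants: 23 keto aldehyde; 24 methyl 2-bromopropanoate
Product: 25 6-tert-butyl 1-methyl (4S,5R)-5-acetyl-5-[2-(1,3-dioxolan-2-yl)ethyl]-3-hydroxy-2-methyl-4-[3-(TBDPS-oxy)propyl]hexanedioate (epimers at C2 and C3)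
Conditions: Zn (activated), THF, 0 °C → rt; aq. NH4Cl
Reagents that add atoms: none
Why: Reformatsky reaction: the zinc enolate adds to the aldehyde and not to the hindered methyl ketone and is too weakly basic to enolise either; the two new stereocentres are removed in steps 16 and 17.

Step 16
Reactants: 25 β-hydroxy ester
Product: 26 6-tert-butyl 1-methyl (4S,5R)-5-acetyl-5-[2-(1,3-dioxolan-2-yl)ethyl]-2-methyl-3-oxo-4-[3-(TBDPS-oxy)propyl]hexanedioate (epimers at C2)
Conditions: Dess–Martin periodinane, NaHCO3, CH2Cl2, rt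
Reagents that add atoms: none
Why: Dess–Martin oxidation of the secondary alcohol gives the α-methyl β-keto ester needed for stereodefined enol sulfonylation.

Step 17
Reactants: 26 β-keto ester
Product: 27 6-tert-butyl 1-methyl (2E,4S,5R)-5-acetyl-5-[2-(1,3-dioxolan-2-yl)ethyl]-2-methyl-3-(tosyloxy)-4-[3-(TBDPS-oxy)propyl]hex-2-enedioate
Conditions: TsCl, N-methylimidazole, Et3N, toluene, 0 °C → rt
Reagents that add atoms: 4-methylbenzenesulfonyl chloride (Cc1ccc(S(=O)(=O)Cl)cc1)
Why: O-sulfonylation of the amine-generated (non-chelated) β-keto ester enolate is expected to give the (E)-enol tosylate, with OTs trans to CO2Me; this fixes the later enal geometry (carbonyl cis to the stereogenic CH).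

Step 18
Reactants: 27 (E)-enol tosylate
Product: 28 6-tert-butyl 1-methyl (2Z,4R,5R)-5-acetyl-5-[2-(1,3-dioxolan-2-yl)ethyl]-3-ethenyl-2-methyl-4-[3-(TBDPS-oxy)propyl]hex-2-enedioate
Conditions: vinylboronic acid pinacol ester, Pd(OAc)2 (5 mol %), SPhos (10 mol %), K3PO4, THF/H2O, 60 °C
Reagents that add atoms: vinylboronic acid pinacol ester (C=CB1OC(C)(C)C(C)(C)O1)
Why: Suzuki–Miyaura coupling of an enol sulfonate proceeds with retention of alkene geometry, so the vinyl group takes the place of OTs cis to the methyl.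

Step 19
Reactants: 28 dienoate
Product: 30 6-tert-butyl 1-methyl (2Z,4R,5R)-5-acetyl-5-[2-(1,3-dioxolan-2-yl)ethyl]-3-(2-hydroxyethyl)-2-methyl-4-[3-(TBDPS-oxy)propyl]hex-2-enedioate, via alkyl-9-BBN adduct 29 (not isolated)
Conditions: 9-BBN, THF, 0 °C → rt; then H2O2, pH 7 phosphate buffer, 0 °C → rt
Reagents that add atoms: hydrogen peroxide (OO)
Why: Anti-Markovnikov hydroboration with 9-BBN should take only the terminal vinyl group (the tetrasubstituted electron-poor alkene and the hindered ketone are slow), and neutral oxidation gives the primary alcohol, which cannot lactonise because its arm is trans to the ester.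

Step 20
Reactants: 30 primary alcohol
Product: 31 6-tert-butyl 1-methyl (2Z,4R,5R)-5-acetyl-5-[2-(1,3-dioxolan-2-yl)ethyl]-3-(2-iodoethyl)-2-methyl-4-[3-(TBDPS-oxy)propyl]hex-2-enedioate
Conditions: I2, PPh3, imidazole, CH2Cl2, 0 °C
Reagents that add atoms: iodine (II)
Why: Appel iodination converts the unhindered primary alcohol into the iodide under nearly neutral conditions that leave the β-keto ester, acetal and silyl ether alone.

Step 21
Reactants: 31 iodo keto ester
Product: 32 tert-butyl (1R,2S,6R)-1-[2-(1,3-dioxolan-2-yl)ethyl]-2-hydroxy-5-[(2Z)-1-methoxy-1-oxopropan-2-ylidene]-2-methyl-6-[3-(TBDPS-oxy)propyl]cyclohexane-1-carboxylate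
Conditions: SmI2 (2.5 equiv), Fe(dbm)3 (2 mol %), THF, −78 → 0 °C; aq. NH4Cl
Reagents that add atoms: none
Why: Divalent samarium reduces the primary C–I bond (alkyl radical, then alkylsamarium), so that C5 changes from an acceptor into a carbon nucleophile that adds to the C6 ketone. The closest known reaction type is the samarium Barbier cyclisation of 2-(ω-iodoalkyl) β-keto esters to 2-hydroxycycloalkane carboxylates. The six-membered ring closes in the 6-exo-trig mode (attack on the carbonyl carbon, oxygen outside the ring). The new stereocentre C6 is controlled by chelation: trivalent samarium bridges the ketone oxygen and the tert-butyl ester carbonyl on C1 in a six-membered chelate, and the tethered C5 can reach only the carbonyl face on the side of C2, which should place OH cis to the ester (the later CH2OH) and CH3 cis to the acetal arm. The step needs chemoselectivity for C–I over the enoate, the tert-butyl ester and the acetal; the hindered tetrasubstituted enoate and the absence of HMPA or a proton source should secure this. No intermediate involves the enoate carbons, so its (Z)-geometry is kept.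

Step 22
Reactants: 32 ring B acetal
Product: 33 tert-butyl (1R,2S,6R)-2-hydroxy-5-[(2Z)-1-methoxy-1-oxopropan-2-ylidene]-2-methyl-1-(3-oxopropyl)-6-[3-(TBDPS-oxy)propyl]cyclohexane-1-carboxylate
Conditions: PPTS, acetone/H2O (9:1), 50 °C
Reagents that add atoms: none
Why: Mild acid-catalysed acetal hydrolysis frees the aldehyde (partly as its six-membered lactol with the tertiary OH) without cleaving the TBDPS ether or the tert-butyl ester.

Step 23
Reactants: 33 ring B aldehyde; 34 2-(triphenylphosphoranylidene)propanal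
Product: 35 tert-butyl (1R,2S,6R)-2-hydroxy-5-[(2Z)-1-methoxy-1-oxopropan-2-ylidene]-2-methyl-1-[(3E)-4-methyl-5-oxopent-3-en-1-yl]-6-[3-(TBDPS-oxy)propyl]cyclohexane-1-carboxylate
Conditions: toluene, 90 °C
Reagents that add atoms: none
Why: Wittig reaction of a stabilised ylide with the aldehyde (reacting through the open form of the lactol) should give the (E)-trisubstituted enal, and the product enal is much less reactive toward the ylide.

Step 24
Reactants: 35 ring B enal; 13 ring A sulfone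
Product: 36 tert-butyl (1R,2S,6R)-2-hydroxy-5-[(2Z)-1-methoxy-1-oxopropan-2-ylidene]-2-methyl-1-{(3E,5E)-4-methyl-6-[(1R,3S)-2,2,3-trimethyl-6-methylidenecyclohexyl]hexa-3,5-dien-1-yl}-6-[3-(TBDPS-oxy)propyl]cyclohexane-1-carboxylate
Conditions: 13, KHMDS, DME, −78 °C; then 35, −78 °C → rt
Reagents that add atoms: none
Why: Julia–Kocienski olefination of the pre-metalated phenyltetrazolyl sulfone with the enal should form the new disubstituted alkene (E) by addition, Smiles rearrangement and loss of SO2; the sulfonyl carbanion is too weak a base to deprotonate the tertiary alcohol.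

Step 25
Reactants: 36 coupled diester
Product: 37 (2Z)-2-[(2R,3S,4S)-4-hydroxy-3-(hydroxymethyl)-4-methyl-3-{(3E,5E)-4-methyl-6-[(1R,3S)-2,2,3-trimethyl-6-methylidenecyclohexyl]hexa-3,5-dien-1-yl}-2-[3-(TBDPS-oxy)propyl]cyclohexylidene]propan-1-ol
Conditions: LiAlH4, THF, 0 → 40 °C
Reagents that add atoms: none
Why: Hydride reduction takes the conjugated methyl ester to the allylic alcohol (1,2-reduction of a hindered tetrasubstituted enoate) and the tert-butyl ester to the neopentyl CH2OH, and leaves the unactivated alkenes alone.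

Step 26
Reactants: 37 silyl ether triol
Product: 38 (2Z)-2-[(2R,3S,4S)-4-hydroxy-3-(hydroxymethyl)-2-(3-hydroxypropyl)-4-methyl-3-{(3E,5E)-4-methyl-6-[(1R,3S)-2,2,3-trimethyl-6-methylidenecyclohexyl]hexa-3,5-dien-1-yl}cyclohexylidene]propan-1-ol
Conditions: TBAF, THF, rt
Reagents that add atoms: none
Why: Fluoride-mediated desilylation frees the hydroxypropyl group before the base-sensitive enal is made.

Step 27
Reactants: 38 tetraol
Product: 39 (2Z)-2-[(2R,3S,4S)-4-hydroxy-3-(hydroxymethyl)-2-(3-hydroxypropyl)-4-methyl-3-{(3E,5E)-4-methyl-6-[(1R,3S)-2,2,3-trimethyl-6-methylidenecyclohexyl]hexa-3,5-dien-1-yl}cyclohexylidene]propanal (CNP0149035.1)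
Conditions: MnO2 (activated), CH2Cl2, rt
Reagents that add atoms: none
Why: Manganese dioxide oxidises only the allylic primary alcohol, so the enal is formed with the alkene geometry fixed in step 17 while the two saturated primary alcohols and the tertiary alcohol remain.

**Compound list**
1 | 2-methylcyclohex-2-en-1-one | CC1=CCCCC1=O | starting material
2 | bromomagnesium (3S)-2,3-dimethylcyclohex-1-en-1-olate | Br[Mg]OC1=C(C)[C@@H](C)CCC1 | intermediate (not isolated)
3 | (3S)-2,2,3-trimethylcyclohexan-1-one | O=C1CCC[C@H](C)C1(C)C | intermediate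
4 | 2,4,6-tri(propan-2-yl)benzenesulfonohydrazide | CC(C)c1cc(C(C)C)c(S(=O)(=O)NN)c(C(C)C)c1 | starting material
5 | N'-[(3S)-2,2,3-trimethylcyclohexylidene]-2,4,6-tri(propan-2-yl)benzenesulfonohydrazide | CC(C)c1cc(C(C)C)c(S(=O)(=O)NN=C2CCC[C@H](C)C2(C)C)c(C(C)C)c1 | intermediate
6 | [(5S)-5,6,6-trimethylcyclohex-1-en-1-yl]lithium | [Li]C1=CCC[C@H](C)C1(C)C | intermediate (not isolated)
7 | [(5S)-5,6,6-trimethylcyclohex-1-en-1-yl]methanol | OCC1=CCC[C@H](C)C1(C)C | intermediate
8 | [2-(hydroxymethyl)-3,3,4-trimethylcyclohexyl]borane, configured as in 9 | B[C@H]1CC[C@H](C)C(C)(C)[C@@H]1CO | intermediate (not isolated)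
9 | (1S,2R,4S)-2-(hydroxymethyl)-3,3,4-trimethylcyclohexan-1-ol | O[C@H]1CC[C@H](C)C(C)(C)[C@@H]1CO | intermediate
10 | (1S,2S,4S)-3,3,4-trimethyl-2-{[(1-phenyl-1H-tetrazol-5-yl)sulfanyl]methyl}cyclohexan-1-ol | O[C@H]1CC[C@H](C)C(C)(C)[C@@H]1CSc1nnnn1-c1ccccc1 | intermediate
11 | (2S,4S)-3,3,4-trimethyl-2-{[(1-phenyl-1H-tetrazol-5-yl)sulfanyl]methyl}cyclohexan-1-one | O=C1CC[C@H](C)C(C)(C)[C@@H]1CSc1nnnn1-c1ccccc1 | intermediate
12 | 1-phenyl-5-({[(1R,3S)-2,2,3-trimethyl-6-methylidenecyclohexyl]methyl}sulfanyl)-1H-tetrazole | C=C1CC[C@H](C)C(C)(C)[C@@H]1CSc1nnnn1-c1ccccc1 | intermediate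
13 | 1-phenyl-5-({[(1R,3S)-2,2,3-trimethyl-6-methylidenecyclohexyl]methyl}sulfonyl)-1H-tetrazole | C=C1CC[C@H](C)C(C)(C)[C@@H]1CS(=O)(=O)c1nnnn1-c1ccccc1 | intermediate
14 | tert-butyl(diphenyl)(prop-2-en-1-yloxy)silane | C=CCO[Si](C(C)(C)C)(c1ccccc1)c1ccccc1 | starting material
15 | 4-bromofuran-2(5H)-one | O=C1C=C(Br)CO1 | starting material
16 | 9-{3-[tert-butyl(diphenyl)silyl]oxypropyl}-9-borabicyclo[3.3.1]nonane | CC(C)(C)[Si](OCCCB1C2CCCC1CCC2)(c1ccccc1)c1ccccc1 | intermediate (not isolated)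
17 | 4-{3-[tert-butyl(diphenyl)silyl]oxypropyl}furan-2(5H)-one | O=C1C=C(CCCO[Si](C(C)(C)C)(c2ccccc2)c2ccccc2)CO1 | intermediate
18 | (4S)-4-{3-[tert-butyl(diphenyl)silyl]oxypropyl}oxolan-2-one | O=C1C[C@H](CCCO[Si](C(C)(C)C)(c2ccccc2)c2ccccc2)CO1 | intermediate
19 | tert-butyl (3S,4S)-4-{3-[tert-butyl(diphenyl)silyl]oxypropyl}-2-oxooxolane-3-carboxylate (3,4-trans) | CC(C)(C)OC(=O)[C@H]1[C@H](CCCO[Si](C(C)(C)C)(c2ccccc2)c2ccccc2)COC1=O | intermediate
20 | 2-(2-bromoethyl)-1,3-dioxolane | BrCCC1OCCO1 | starting material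
21 | tert-butyl (3R,4S)-3-[2-(1,3-dioxolan-2-yl)ethyl]-4-{3-[tert-butyl(diphenyl)silyl]oxypropyl}-2-oxooxolane-3-carboxylate | C1(CC[C@@]2(C(=O)OC(C)(C)C)[C@H](CCCO[Si](C(C)(C)C)(c3ccccc3)c3ccccc3)COC2=O)OCCO1 | intermediate
22 | tert-butyl (2R,3S)-2-acetyl-6-{[tert-butyl(diphenyl)silyl]oxy}-2-[2-(1,3-dioxolan-2-yl)ethyl]-3-(hydroxymethyl)hexanoate (open form of the hemiketal) | C1(CC[C@@](C(C)=O)(C(=O)OC(C)(C)C)[C@H](CCCO[Si](C(C)(C)C)(c2ccccc2)c2ccccc2)CO)OCCO1 | intermediate
23 | tert-butyl (2R,3S)-2-acetyl-6-{[tert-butyl(diphenyl)silyl]oxy}-2-[2-(1,3-dioxolan-2-yl)ethyl]-3-formylhexanoate | C1(CC[C@@](C(C)=O)(C(=O)OC(C)(C)C)[C@H](CCCO[Si](C(C)(C)C)(c2ccccc2)c2ccccc2)C=O)OCCO1 | intermediate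
24 | methyl 2-bromopropanoate | CC(Br)C(=O)OC | starting material
25 | 6-tert-butyl 1-methyl (4S,5R)-5-acetyl-4-{3-[tert-butyl(diphenyl)silyl]oxypropyl}-5-[2-(1,3-dioxolan-2-yl)ethyl]-3-hydroxy-2-methylhexanedioate (epimers at C2 and C3) | C1(CC[C@@](C(C)=O)(C(=O)OC(C)(C)C)[C@H](CCCO[Si](C(C)(C)C)(c2ccccc2)c2ccccc2)C(O)C(C)C(=O)OC)OCCO1 | intermediate
26 | 6-tert-butyl 1-methyl (4S,5R)-5-acetyl-4-{3-[tert-butyl(diphenyl)silyl]oxypropyl}-5-[2-(1,3-dioxolan-2-yl)ethyl]-2-methyl-3-oxohexanedioate (epimers at C2) | C1(CC[C@@](C(C)=O)(C(=O)OC(C)(C)C)[C@H](CCCO[Si](C(C)(C)C)(c2ccccc2)c2ccccc2)C(=O)C(C)C(=O)OC)OCCO1 | intermediate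
27 | 6-tert-butyl 1-methyl (2E,4S,5R)-5-acetyl-4-{3-[tert-butyl(diphenyl)silyl]oxypropyl}-5-[2-(1,3-dioxolan-2-yl)ethyl]-2-methyl-3-{[(4-methylphenyl)sulfonyl]oxy}hex-2-enedioate | C1(CC[C@@](C(C)=O)(C(=O)OC(C)(C)C)[C@H](CCCO[Si](C(C)(C)C)(c2ccccc2)c2ccccc2)/C(OS(=O)(=O)c2ccc(C)cc2)=C(/C)C(=O)OC)OCCO1 | intermediate
28 | 6-tert-butyl 1-methyl (2Z,4R,5R)-5-acetyl-4-{3-[tert-butyl(diphenyl)silyl]oxypropyl}-5-[2-(1,3-dioxolan-2-yl)ethyl]-3-ethenyl-2-methylhex-2-enedioate | C1(CC[C@@](C(C)=O)(C(=O)OC(C)(C)C)[C@H](CCCO[Si](C(C)(C)C)(c2ccccc2)c2ccccc2)/C(C=C)=C(/C)C(=O)OC)OCCO1 | intermediate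
29 | 9-BBN adduct of 28 at the terminal vinyl carbon | C1(CC[C@@](C(C)=O)(C(=O)OC(C)(C)C)[C@H](CCCO[Si](C(C)(C)C)(c2ccccc2)c2ccccc2)/C(CCB2C3CCCC2CCC3)=C(/C)C(=O)OC)OCCO1 | intermediate (not isolated)
30 | 6-tert-butyl 1-methyl (2Z,4R,5R)-5-acetyl-4-{3-[tert-butyl(diphenyl)silyl]oxypropyl}-5-[2-(1,3-dioxolan-2-yl)ethyl]-3-(2-hydroxyethyl)-2-methylhex-2-enedioate | C1(CC[C@@](C(C)=O)(C(=O)OC(C)(C)C)[C@H](CCCO[Si](C(C)(C)C)(c2ccccc2)c2ccccc2)/C(CCO)=C(/C)C(=O)OC)OCCO1 | intermediate
31 | 6-tert-butyl 1-methyl (2Z,4R,5R)-5-acetyl-4-{3-[tert-butyl(diphenyl)silyl]oxypropyl}-5-[2-(1,3-dioxolan-2-yl)ethyl]-3-(2-iodoethyl)-2-methylhex-2-enedioate | C1(CC[C@@](C(C)=O)(C(=O)OC(C)(C)C)[C@H](CCCO[Si](C(C)(C)C)(c2ccccc2)c2ccccc2)/C(CCI)=C(/C)C(=O)OC)OCCO1 | intermediate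
32 | tert-butyl (1R,2S,6R)-6-{3-[tert-butyl(diphenyl)silyl]oxypropyl}-1-[2-(1,3-dioxolan-2-yl)ethyl]-2-hydroxy-5-[(2Z)-1-methoxy-1-oxopropan-2-ylidene]-2-methylcyclohexane-1-carboxylate | C1(CC[C@@]2(C(=O)OC(C)(C)C)[C@H](CCCO[Si](C(C)(C)C)(c3ccccc3)c3ccccc3)/C(=C(/C)C(=O)OC)CC[C@]2(C)O)OCCO1 | intermediate
33 | tert-butyl (1R,2S,6R)-6-{3-[tert-butyl(diphenyl)silyl]oxypropyl}-2-hydroxy-5-[(2Z)-1-methoxy-1-oxopropan-2-ylidene]-2-methyl-1-(3-oxopropyl)cyclohexane-1-carboxylate | O=CCC[C@@]1(C(=O)OC(C)(C)C)[C@H](CCCO[Si](C(C)(C)C)(c2ccccc2)c2ccccc2)/C(=C(/C)C(=O)OC)CC[C@]1(C)O | intermediate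
34 | 2-(triphenylphosphoranylidene)propanal | CC(C=O)=P(c1ccccc1)(c1ccccc1)c1ccccc1 | starting material
35 | tert-butyl (1R,2S,6R)-6-{3-[tert-butyl(diphenyl)silyl]oxypropyl}-2-hydroxy-5-[(2Z)-1-methoxy-1-oxopropan-2-ylidene]-2-methyl-1-[(3E)-4-methyl-5-oxopent-3-en-1-yl]cyclohexane-1-carboxylate | O=C/C(C)=C/CC[C@@]1(C(=O)OC(C)(C)C)[C@H](CCCO[Si](C(C)(C)C)(c2ccccc2)c2ccccc2)/C(=C(/C)C(=O)OC)CC[C@]1(C)O | intermediate
36 | tert-butyl (1R,2S,6R)-6-{3-[tert-butyl(diphenyl)silyl]oxypropyl}-2-hydroxy-5-[(2Z)-1-methoxy-1-oxopropan-2-ylidene]-2-methyl-1-{(3E,5E)-4-methyl-6-[(1R,3S)-2,2,3-trimethyl-6-methylidenecyclohexyl]hexa-3,5-dien-1-yl}cyclohexane-1-carboxylate | C=C1CC[C@H](C)C(C)(C)[C@@H]1/C=C/C(C)=C/CC[C@@]1(C(=O)OC(C)(C)C)[C@H](CCCO[Si](C(C)(C)C)(c2ccccc2)c2ccccc2)/C(=C(/C)C(=O)OC)CC[C@]1(C)O | intermediate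
37 | (2Z)-2-[(2R,3S,4S)-2-{3-[tert-butyl(diphenyl)silyl]oxypropyl}-4-hydroxy-3-(hydroxymethyl)-4-methyl-3-{(3E,5E)-4-methyl-6-[(1R,3S)-2,2,3-trimethyl-6-methylidenecyclohexyl]hexa-3,5-dien-1-yl}cyclohexylidene]propan-1-ol | C=C1CC[C@H](C)C(C)(C)[C@@H]1/C=C/C(C)=C/CC[C@@]1(CO)[C@H](CCCO[Si](C(C)(C)C)(c2ccccc2)c2ccccc2)/C(=C(/C)CO)CC[C@]1(C)O | intermediate
38 | (2Z)-2-[(2R,3S,4S)-4-hydroxy-3-(hydroxymethyl)-2-(3-hydroxypropyl)-4-methyl-3-{(3E,5E)-4-methyl-6-[(1R,3S)-2,2,3-trimethyl-6-methylidenecyclohexyl]hexa-3,5-dien-1-yl}cyclohexylidene]propan-1-ol | C=C1CC[C@H](C)C(C)(C)[C@@H]1/C=C/C(C)=C/CC[C@@]1(CO)[C@H](CCCO)/C(=C(/C)CO)CC[C@]1(C)O | intermediate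
39 | (2Z)-2-[(2R,3S,4S)-4-hydroxy-3-(hydroxymethyl)-2-(3-hydroxypropyl)-4-methyl-3-{(3E,5E)-4-methyl-6-[(1R,3S)-2,2,3-trimethyl-6-methylidenecyclohexyl]hexa-3,5-dien-1-yl}cyclohexylidene]propanal | C=C1CC[C@H](C)C(C)(C)[C@@H]1/C=C/C(C)=C/CC[C@@]1(CO)[C@H](CCCO)/C(=C(/C)C=O)CC[C@]1(C)O | target

**Step count and risks**
Total steps: 27. Longest linear sequence: 19 steps (steps 9 to 27); the ring A sulfone (steps 1 to 8) joins in step 24.

Steps most likely to fail:

1. Step 21. The carbon–iodine bond may be reduced to C–H, or the chelated ketone to the secondary alcohol, before the ring closes. The fallback sets out from alcohol 30. Dess–Martin oxidation should give the keto aldehyde F1. SmI2 (THF, t-BuOH, −78 °C) should then join the aldehyde and ketone carbons in a chelation-controlled pinacol cyclisation to the cis-diol F2. The secondary hydroxyl is acylated with O-phenyl chlorothionoformate (pyridine, DMAP) to the phenyl thionocarbonate F3, and Bu3SnH/AIBN (toluene, 80 °C, Barton–McCombie deoxygenation) removes it. The sequence comes back to the route at 32.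

2. Step 17. Geometric control may be lost, or enolisation may be slow, in the sulfonylation of the hindered β-keto ester, which would carry the wrong enal geometry forward. The fallback sets out from keto aldehyde 23. Ohira–Bestmann homologation (dimethyl (1-diazo-2-oxopropyl)phosphonate, Cs2CO3, MeOH, 0 °C) should give the terminal alkyne F4. Oxidative methoxycarbonylation (PdCl2 cat., CuCl2, NaOAc, CO, MeOH) gives the ynoate F5. Syn-carbocupration with the divinylcuprate from vinylmagnesium bromide and CuBr·SMe2 (THF, −78 °C), followed by trapping of the alkenylcopper with MeI/DMPU, places vinyl and methyl cis. This comes back to the route at dienoate 28.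

3. Step 13. Methyllithium may over-add or attack the ester, or the liberated alkoxide may cleave the new β-keto ester (retro-Claisen). The fallback sets out from lactone 21. Petasis methylenation of the lactone carbonyl with Cp2Ti(CH3)2 (toluene, 70 °C) should give the exocyclic enol ether F6, and hydrolysis with aqueous oxalic acid (THF, rt) then gives the methyl ketone and the free alcohol. This comes back to the route at 22.

Further compounds
F1 | step 21 | 6-tert-butyl 1-methyl (2Z,4R,5R)-5-acetyl-4-{3-[tert-butyl(diphenyl)silyl]oxypropyl}-5-[2-(1,3-dioxolan-2-yl)ethyl]-2-methyl-3-(2-oxoethyl)hex-2-enedioate | C1(CC[C@@](C(C)=O)(C(=O)OC(C)(C)C)[C@H](CCCO[Si](C(C)(C)C)(c2ccccc2)c2ccccc2)/C(CC=O)=C(/C)C(=O)OC)OCCO1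
F2 | step 21 | cis-2,3-diol analogue of 32 (extra secondary hydroxyl on the ring carbon next to the carbinol carbon, cis to the tertiary OH) | C1(CC[C@@]2(C(=O)OC(C)(C)C)[C@H](CCCO[Si](C(C)(C)C)(c3ccccc3)c3ccccc3)/C(=C(/C)C(=O)OC)C[C@H](O)[C@]2(C)O)OCCO1
F3 | step 21 | O-phenyl thionocarbonate of F2 at the secondary hydroxyl | C1(CC[C@@]2(C(=O)OC(C)(C)C)[C@H](CCCO[Si](C(C)(C)C)(c3ccccc3)c3ccccc3)/C(=C(/C)C(=O)OC)C[C@H](OC(=S)Oc3ccccc3)[C@]2(C)O)OCCO1
F4 | step 17 | tert-butyl 2-acetyl-6-{[tert-butyl(diphenyl)silyl]oxy}-2-[2-(1,3-dioxolan-2-yl)ethyl]-3-ethynylhexanoate, configured as 23 | C1(CC[C@@](C(C)=O)(C(=O)OC(C)(C)C)[C@H](CCCO[Si](C(C)(C)C)(c2ccccc2)c2ccccc2)C#C)OCCO1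
F5 | step 17 | 6-tert-butyl 1-methyl 5-acetyl-4-{3-[tert-butyl(diphenyl)silyl]oxypropyl}-5-[2-(1,3-dioxolan-2-yl)ethyl]hex-2-ynedioate, configured as 23 | C1(CC[C@@](C(C)=O)(C(=O)OC(C)(C)C)[C@H](CCCO[Si](C(C)(C)C)(c2ccccc2)c2ccccc2)C#CC(=O)OC)OCCO1
F6 | step 13 | tert-butyl 3-[2-(1,3-dioxolan-2-yl)ethyl]-4-{3-[tert-butyl(diphenyl)silyl]oxypropyl}-2-methylideneoxolane-3-carboxylate, configured as 21 | C1(CC[C@@]2(C(=O)OC(C)(C)C)[C@H](CCCO[Si](C(C)(C)C)(c3ccccc3)c3ccccc3)COC2=C)OCCO1
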